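The ratio of target to substrate left, divided by the substrate charged, is here called the reach. Larch at 8.00 min gives 20.2 M⁻¹ and oak at 5.00 min gives 18.5 M⁻¹. Their products of free enzyme and time are about equal, though larch holds twice oak's substrate. The reach therefore shifts with the charge by only 9.42 %.

| flask | substrate | free enzyme | temperature | remark | time |
|---|---|---|---|---|---|
| larch | 0.20 M | 0.13 mM | −10 °C | run made earlier |  |
| alder | 0.20 M | 0.30 mM | 10 °C | run made earlier |  |
| oak | 0.10 M | 0.20 mM | −10 °C | run made earlier |  |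
| zeta | 0.20 M | 0.20 mM | −5 °C |  | 12 min |
| delta | 0.20 M | 0.20 mM | 25 °C |  | 12 min |

| run | time / min | target / % | substrate / % |
|---|---|---|---|
| larch | 0.417 | 28.8 | 70.6 |
| larch | 1.00 | 49.0 | 51.5 |
| larch | 2.00 | 62.6 | 37.7 |
| larch | 3.00 | 69.4 | 30.6 |
| larch | 4.00 | 73.0 | 26.7 |
| larch | 6.00 | 77.6 | 22.2 |
| larch | 8.00 | 80.4 | 19.9 |
| alder | 0.500 | 53.6 | 46.5 |
| alder | 1.00 | 64.7 | 35.6 |
| alder | 1.33 | 68.4 | 32.1 |
| alder | 2.00 | 72.1 | 27.6 |
| alder | 2.50 | 74.0 | 26.3 |
| alder | 3.00 | 74.6 | 24.8 |
| alder | 4.00 | 76.9 | 22.7 |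
| oak | 0.667 | 31.5 | 68.8 |
| oak | 2.00 | 51.5 | 48.7 |
| oak | 3.00 | 58.0 | 42.2 |
| oak | 5.00 | 64.8 | 35.1 |
| oak | 8.00 | 69.9 | 30.0 |

(scatter of a reading: 0.3 percentage points)

- the flask that comes out highest in amount of target, in percent of the substrate charged, or "all alike" when all lie within 1.5 percentage points (zeta / delta / all alike)
- target at the end, in percent of the substrate charged, zeta
- target at the end, in percent of the substrate charged, delta

- the numbers in the tables scatter by 0.3 percentage points (one standard deviation)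

Take the slope of the reach to follow free enzyme. Under second-order deactivation, free enzyme falls to τ/(τ+t) of its charge, where τ is its first half-life, so the slope runs as ρ/(τ+t). Two slopes per run give τ and ρ. The slope over the last half of the run, as a share of the slope up to the first reading, is 33.4 % in larch and 16.8 % in alder.

Larch then has τ = 2.69 min and ρ = 14.2 M⁻¹. Alder has τ = 0.306 min and ρ = 6.41 M⁻¹.

Stretching the logarithms of ρ and of τ times free enzyme along temperature gives zeta τ = 1.25 min and ρ = 11.6 M⁻¹. Delta gets τ = 0.168 min and ρ = 3.53 M⁻¹.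

Two extreme flasks can be solved at once. Free enzyme that stays at its charge gives reach ρt/τ. Free enzyme that works whole until τ and then stops gives ρ. Zeta's real curve lies between them: 12 min is 9.60 times τ, so ln((τ+t)/τ) is 2.36, above one and below t/τ. Its mean share in zeta is 24.6 %, which gives reach ρ·ln((τ+t)/τ), and so zeta's reach, target over substrate left per substrate charged, is 27.4 M⁻¹.

| target | stays | stops at τ | mean curve |
|---|---|---|---|
| zeta | 95.7 % | 69.9 % | 84.6 % |
| delta | 98.1 % | 41.4 % | 75.1 % |

Zeta stands above delta by 9.5 percentage points, more than the margin of 1.5 points.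

The forecast names zeta, with 84.5 % (83.3 % to 85.7 %) and 77 % (74 % to 79.5 %), holding that “Deactivation therefore rises faster with temperature than catalysis does, so colder runs reach further.” Its delta stands above the reckoning here.

The flasks give zeta as highest, with target 84.4 % in zeta and 72.9 % in delta.

    free enzyme → unfolded enzyme (k = 7.40 × 10⁻⁴ min⁻¹, Ea = 260 kJ mol⁻¹)
    substrate + free enzyme → target + free enzyme, rate k2*[substrate]^2.5*[free enzyme]/(1 + ([substrate]/Kh2)^2.5) (0.220 M, k = 2.50 × 10⁵ M⁻²·⁵ min⁻¹, Ea = 10.0 kJ mol⁻¹)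
    substrate + free enzyme → spent catalyst A (k = 1.30 M⁻¹ min⁻¹, Ea = 60.0 kJ mol⁻¹)
    2 free enzyme → spent catalyst B (k = 7400 M⁻¹ min⁻¹, Ea = 39.0 kJ mol⁻¹)
    (constants at 25 °C)

Zeta's end reads a reach of 27.1 M⁻¹, against the 27.4 M⁻¹ reckoned. The neighbour flask keeps zeta's free enzyme, temperature and time, and charges 0.12 M of substrate. Carrying the reach 27.4 M⁻¹ to that charge gives target 76.7 %. The neighbour ends with substrate 24.4 % and target 75.6 %.

The readings were computed with constants of no real substance; noise was put on by code.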